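**Assumption:** the target has no stereocentre, and with only three ortho substituents around the ether oxygen it has no stable chiral axis. It is therefore achiral, there is no enantiomer to select, and no SMILES carries a stereodescriptor.

## Retrosynthetic overview
1. 13 ⇒ 12 by removing both O‑methyl groups last. The Br para to the ring‑B OH comes from NH2, and that from NO2 (Sandmeyer). The Br ortho to that OH comes from bromination of nitrophenol 7.
2. Key disconnection: ring B of 7 is cut into aryloxyacetone 4 (C–CO–C) and nitromalonaldehyde 5 (C–C(NO2)–C). An intermolecular aldol condensation is followed by a ring‑closing aldol condensation and tautomerisation.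
3. 4 ⇒ tribromoguaiacol 2 + chloroacetone 3, so the ether oxygen is in place before ring B exists.
4. 2 ⇒ guaiacol 1 + 3 Br2.
5. Ring order: ring A is bought and fully brominated first. Ring B is the only ring formed (step 3).

## Route

**Step 1**
Reactants: 1 guaiacol (2‑methoxyphenol)
Product: 2 2,3,4‑tribromo‑6‑methoxyphenol (4,5,6‑tribromoguaiacol)
Conditions: Br2 (3.1 equiv), AcOH, 10 °C → rt, then 50 °C, 3 h; aq NaHSO3; recrystallise from EtOH
Reagents that add atoms: bromine, BrBr
Why: Electrophilic aromatic bromination in which OH directs two bromines para and ortho to itself and OMe directs the third para to itself, leaving only the C–H next to OMe; no stereocentre is formed.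

**Step 2**
Reactants: 2 2,3,4‑tribromo‑6‑methoxyphenol; 3 chloroacetone
Product: 4 1‑(2,3,4‑tribromo‑6‑methoxyphenoxy)propan‑2‑one
Conditions: K2CO3 (1.5 equiv), 3 (1.3 equiv), DMF, 50 °C, 6 h
Reagents that add atoms: none
Why: Williamson ether synthesis (SN2) of the fully ionised acidic phenol on an activated primary α‑chloroketone, which tolerates the two ortho substituents, and those also block any later benzofuran cyclisation.

**Step 3 (key step)**
Reactants: 4 1‑(2,3,4‑tribromo‑6‑methoxyphenoxy)propan‑2‑one; 5 sodium nitromalonaldehyde monohydrate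
Product: 7 2‑(2,3,4‑tribromo‑6‑methoxyphenoxy)‑4‑nitrophenol, via open‑chain nitro enal 6 (not isolated)
Conditions: 5 (1.2 equiv; shock‑sensitive, handle in small portions), NaOH (2 equiv), EtOH/THF/H2O, 0 °C → rt, 48–72 h; then 2 M HCl
Reagents that add atoms: none
Why: The enolate of 4 undergoes an intermolecular aldol condensation with one formyl group of 5, the other α‑carbon closes the ring by an intramolecular aldol condensation, and tautomerisation gives the phenol (nitromalonaldehyde–ketone [3+3] benzannulation), with only one regioisomer possible because both α‑carbons are used.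

**Step 4**
Reactants: 7 2‑(2,3,4‑tribromo‑6‑methoxyphenoxy)‑4‑nitrophenol
Product: 8 2‑bromo‑4‑nitro‑6‑(2,3,4‑tribromo‑6‑methoxyphenoxy)phenol
Conditions: Br2 (1.05 equiv), NaOAc (1.2 equiv), AcOH, rt, 4 h
Reagents that add atoms: bromine, BrBr
Why: Electrophilic aromatic bromination at the only free position ortho to the partly ionised OH (para is blocked by NO2, which also directs there), while the tribromoanisole ring is far too deactivated to compete.

**Step 5**
Reactants: 8 2‑bromo‑4‑nitro‑6‑(2,3,4‑tribromo‑6‑methoxyphenoxy)phenol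
Product: 9 1,2,3‑tribromo‑4‑(3‑bromo‑2‑methoxy‑5‑nitrophenoxy)‑5‑methoxybenzene
Conditions: MeI (1.5 equiv), K2CO3 (2 equiv), DMF, 40 °C, 12 h
Reagents that add atoms: iodomethane, CI
Why: Williamson O‑methylation of the acidic nitrophenol, done so that the later para‑aminophenol cannot collapse to a quinone diazide on diazotisation.

**Step 6**
Reactants: 9 1,2,3‑tribromo‑4‑(3‑bromo‑2‑methoxy‑5‑nitrophenoxy)‑5‑methoxybenzene
Product: 10 3‑bromo‑4‑methoxy‑5‑(2,3,4‑tribromo‑6‑methoxyphenoxy)aniline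
Conditions: Fe powder (5 equiv), AcOH/EtOH/H2O, 70 °C, 2 h
Reagents that add atoms: none
Why: Béchamp‑type dissolving‑metal reduction of the nitro group, which leaves aryl bromides and aryl ethers untouched, unlike catalytic hydrogenation.

**Step 7**
Reactants: 10 3‑bromo‑4‑methoxy‑5‑(2,3,4‑tribromo‑6‑methoxyphenoxy)aniline
Product: 12 1,2,3‑tribromo‑4‑(3,5‑dibromo‑2‑methoxyphenoxy)‑5‑methoxybenzene, via arenediazonium bromide 11 (not isolated)
Conditions: NaNO2 (1.05 equiv), 48 % HBr, MeCN/H2O, 0 °C; then CuBr (1.2 equiv), 48 % HBr, 0 → 65 °C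
Reagents that add atoms: hydrobromic acid, Br; copper(I) bromide (bromine‑transfer mediator), [Cu+].[Br-]; sodium nitrite, [Na+].[O-]N=O (its N is present only in 11 and leaves as N2)
Why: Diazotisation followed by Sandmeyer bromination replaces NH2 by Br exactly at the carbon that carried the nitro group, so the position is fixed by the ring construction.

**Step 8**
Reactants: 12 1,2,3‑tribromo‑4‑(3,5‑dibromo‑2‑methoxyphenoxy)‑5‑methoxybenzene
Product: 13 3,4,5‑tribromo‑2‑(3,5‑dibromo‑2‑hydroxyphenoxy)phenol (target)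
Conditions: BBr3 (5 equiv), CH2Cl2, −78 °C → rt, 16 h; then H2O
Reagents that add atoms: none
Why: Lewis‑acid aryl methyl ether cleavage removes both methyl groups by bromide attack on CH3, while the diaryl ether and all C–Br bonds are inert.

## Compound list
1 | guaiacol (2‑methoxyphenol) | COc1ccccc1O | starting material
2 | 2,3,4‑tribromo‑6‑methoxyphenol | COc1cc(Br)c(Br)c(Br)c1O | intermediate
3 | chloroacetone | CC(=O)CCl | starting material
4 | 1‑(2,3,4‑tribromo‑6‑methoxyphenoxy)propan‑2‑one | CC(=O)COc1c(OC)cc(Br)c(Br)c1Br | intermediate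
5 | sodium nitromalonaldehyde monohydrate | O.[Na+].[O-]C=C(C=O)[N+](=O)[O-] | starting material
6 | 2‑nitro‑5‑oxo‑4‑(2,3,4‑tribromo‑6‑methoxyphenoxy)hex‑3‑enal (drawn neutral, alkene geometry mobile, not isolated) | CC(=O)C(Oc1c(OC)cc(Br)c(Br)c1Br)=CC(C=O)[N+](=O)[O-] | intermediate
7 | 2‑(2,3,4‑tribromo‑6‑methoxyphenoxy)‑4‑nitrophenol | COc1cc(Br)c(Br)c(Br)c1Oc1cc([N+](=O)[O-])ccc1O | intermediate
8 | 2‑bromo‑4‑nitro‑6‑(2,3,4‑tribromo‑6‑methoxyphenoxy)phenol | COc1cc(Br)c(Br)c(Br)c1Oc1cc([N+](=O)[O-])cc(Br)c1O | intermediate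
9 | 1,2,3‑tribromo‑4‑(3‑bromo‑2‑methoxy‑5‑nitrophenoxy)‑5‑methoxybenzene | COc1cc(Br)c(Br)c(Br)c1Oc1cc([N+](=O)[O-])cc(Br)c1OC | intermediate
10 | 3‑bromo‑4‑methoxy‑5‑(2,3,4‑tribromo‑6‑methoxyphenoxy)aniline | COc1cc(Br)c(Br)c(Br)c1Oc1cc(N)cc(Br)c1OC | intermediate
11 | 3‑bromo‑4‑methoxy‑5‑(2,3,4‑tribromo‑6‑methoxyphenoxy)benzenediazonium bromide (not isolated) | COc1cc(Br)c(Br)c(Br)c1Oc1cc([N+]#N)cc(Br)c1OC.[Br-] | intermediate
12 | 1,2,3‑tribromo‑4‑(3,5‑dibromo‑2‑methoxyphenoxy)‑5‑methoxybenzene | COc1cc(Br)c(Br)c(Br)c1Oc1cc(Br)cc(Br)c1OC | intermediate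
13 | 3,4,5‑tribromo‑2‑(3,5‑dibromo‑2‑hydroxyphenoxy)phenol | Oc1cc(Br)c(Br)c(Br)c1Oc1cc(Br)cc(Br)c1O | target

## Summary
Total step count: 8. Longest linear sequence: 8 (1 → 13; compounds 3 and 5 are bought).

## The three steps most likely to fail

**Step 3.** The risks are a slow or low‑yielding benzannulation, self‑condensation of 4, and decay of 5 in base.

The fallback sets out from 2 and comes back at 13. It builds ring B by a Michael/aldol annulation instead.
- 2 is O‑alkylated with tert‑butyl 2‑chloroacetoacetate (K2CO3, DMF) to give racemic tert‑butyl 3‑oxo‑2‑(2,3,4‑tribromo‑6‑methoxyphenoxy)butanoate F1.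
- Et3N‑catalysed intermolecular Michael addition to acrolein (MeCN, 0 °C) gives racemic tert‑butyl 2‑acetyl‑5‑oxo‑2‑(2,3,4‑tribromo‑6‑methoxyphenoxy)pentanoate F2.
- TsOH in refluxing toluene brings about aldol condensation, tert‑butyl ester cleavage and decarboxylation. The product is racemic 6‑(2,3,4‑tribromo‑6‑methoxyphenoxy)cyclohex‑2‑en‑1‑one F3, whose stereocentre disappears in the next operation.
- DDQ in refluxing dioxane dehydrogenates it to 2‑(2,3,4‑tribromo‑6‑methoxyphenoxy)phenol F4.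
- Br2 (2 equiv, AcOH, rt) enters para and ortho to the free OH to give 2,4‑dibromo‑6‑(2,3,4‑tribromo‑6‑methoxyphenoxy)phenol F5.
- BBr3 under the step 8 conditions gives 13.

**Step 7.** The risk is that phenol, reduced arene or biaryl forms in the copper step.

The fallback sets out from 10 and comes back at 13. The nitrogen is removed and the last bromine is introduced by electrophilic substitution.
- 10 is diazotised (NaNO2, H2SO4/AcOH, 0 °C) and reduced with H3PO2 to 1,2,3‑tribromo‑4‑(3‑bromo‑2‑methoxyphenoxy)‑5‑methoxybenzene F6.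
- BBr3 in CH2Cl2 gives 3,4,5‑tribromo‑2‑(3‑bromo‑2‑hydroxyphenoxy)phenol F7.
- Br2 (1.0 equiv, AcOH, 0 °C) brominates para to the OH of the monobromo ring to give 13. That ring is far more reactive than the tribromo ring.

**Step 1.** The risks are under‑ or over‑bromination and contamination by an isomeric tribromide.

The fallback sets out from 1 and comes back at 2. The middle bromine is placed through nitrogen, so that all directing effects agree.
- 1 is acetylated (Ac2O, pyridine) to 2‑methoxyphenyl acetate F8.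
- Nitration para to the now dominant OMe (HNO3, AcOH, 0 °C) gives 2‑methoxy‑5‑nitrophenyl acetate F9.
- Saponification (aq NaOH, then HCl) gives 2‑methoxy‑5‑nitrophenol F10.
- Reduction (Fe, AcOH) gives 5‑amino‑2‑methoxyphenol F11. Both F10 and F11 can also be bought.
- Br2 (2 equiv, AcOH, 0 °C) enters the two positions ortho to NH2, which are also ortho and para to OH, giving 3‑amino‑2,4‑dibromo‑6‑methoxyphenol F12.
- Diazotisation (NaNO2, H2SO4/AcOH) followed by CuBr/HBr gives 2.

## Further compounds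
F1 | step 3 | tert‑butyl 3‑oxo‑2‑(2,3,4‑tribromo‑6‑methoxyphenoxy)butanoate (racemic) | CC(=O)C(Oc1c(OC)cc(Br)c(Br)c1Br)C(=O)OC(C)(C)C
F2 | step 3 | tert‑butyl 2‑acetyl‑5‑oxo‑2‑(2,3,4‑tribromo‑6‑methoxyphenoxy)pentanoate (racemic) | CC(=O)C(CCC=O)(Oc1c(OC)cc(Br)c(Br)c1Br)C(=O)OC(C)(C)C
F3 | step 3 | 6‑(2,3,4‑tribromo‑6‑methoxyphenoxy)cyclohex‑2‑en‑1‑one (racemic) | O=C1C=CCCC1Oc1c(OC)cc(Br)c(Br)c1Br
F4 | step 3 | 2‑(2,3,4‑tribromo‑6‑methoxyphenoxy)phenol | COc1cc(Br)c(Br)c(Br)c1Oc1ccccc1O
F5 | step 3 | 2,4‑dibromo‑6‑(2,3,4‑tribromo‑6‑methoxyphenoxy)phenol | COc1cc(Br)c(Br)c(Br)c1Oc1cc(Br)cc(Br)c1O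
F6 | step 7 | 1,2,3‑tribromo‑4‑(3‑bromo‑2‑methoxyphenoxy)‑5‑methoxybenzene | COc1cc(Br)c(Br)c(Br)c1Oc1cccc(Br)c1OC
F7 | step 7 | 3,4,5‑tribromo‑2‑(3‑bromo‑2‑hydroxyphenoxy)phenol | Oc1cc(Br)c(Br)c(Br)c1Oc1cccc(Br)c1O
F8 | step 1 | 2‑methoxyphenyl acetate | COc1ccccc1OC(C)=O
F9 | step 1 | 2‑methoxy‑5‑nitrophenyl acetate | COc1ccc(cc1OC(C)=O)[N+](=O)[O-]
F10 | step 1 | 2‑methoxy‑5‑nitrophenol | COc1ccc(cc1O)[N+](=O)[O-]
F11 | step 1 | 5‑amino‑2‑methoxyphenol | COc1ccc(N)cc1O
F12 | step 1 | 3‑amino‑2,4‑dibromo‑6‑methoxyphenol | COc1cc(Br)c(N)c(Br)c1O
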